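## Retrosynthetic overview

1. The target comes from site-selective saturation of the C2=C3 olefin of a ten-membered 2Z,4E-diene.
2. That diene comes from ring-closing metathesis between a terminal 1,3-diene and a vinyl oxirane, the only step that forms the carbocycle.
3. The metathesis substrate comes from an Evans–Tishchenko reaction of a β-hydroxy ketone with 3,4,5-trimethoxybenzaldehyde, which sets C9 and places the aroyl group on O7.
4. The β-hydroxy ketone comes from a syn boron aldol between an epoxy ketone (fragment A, oxirane from a Sharpless epoxidation) and a dienal (fragment B, Negishi carboalumination).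
5. Ring order: the oxirane is made first (step 2), the ten-membered ring second (step 13).

Assumption: the SMILES is read literally, i.e. a cis-fused oxirane (ring carbons C2 and C9 cis on the oxirane), a 4E olefin and (1S,7S,8S,9R,10R). Locants are those of 11-oxabicyclo[8.1.0]undecane: C1 = methyl-bearing oxirane carbon, C5 = olefinic methyl carbon, C7 = aroyloxy, C8 = isopropyl, C9 = hydroxyl, C10 = oxirane CH.

## Fragment A (epoxy ketone)

Step 1
Reactants: 1 (2Z)-3-methylpent-2-en-4-yn-1-ol
Product: 2 (2Z)-3-methylpenta-2,4-dien-1-ol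
Conditions: H2 (1 atm), Pd/CaCO3 poisoned by Pb(OAc)2, quinoline, EtOAc, rt, stopped after 1 equiv H2
Reagents that add atoms: none
Why: Lindlar semi-hydrogenation stops at the alkene on the poisoned palladium surface and leaves the trisubstituted 2Z olefin, which later becomes the cis-oxirane, untouched.

Step 2
Reactants: 2 (2Z)-3-methylpenta-2,4-dien-1-ol
Product: 3 [(2R,3S)-3-ethenyl-3-methyloxiran-2-yl]methanol
Conditions: Ti(OiPr)4 (20 mol%), D-(−)-diethyl tartrate (24 mol%), t-BuOOH (1.5 equiv, decane), 4 Å MS, CH2Cl2, −20 °C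
Reagents that add atoms: tert-butyl hydroperoxide CC(C)(C)OO
Why: In this Katsuki–Sharpless asymmetric epoxidation only the olefin bearing the allylic hydroxyl reacts, and the D-(−)-tartrate delivers oxygen to the face that gives (2R,3S), the mirror image of the (2S,3R) series known for nerol-type Z-alcohols with the L-(+)-tartrate, so C1, C10 and the cis fusion are fixed here.

Step 3
Reactants: 3 [(2R,3S)-3-ethenyl-3-methyloxiran-2-yl]methanol
Product: 4 (2S,3S)-3-ethenyl-3-methyloxirane-2-carbaldehyde
Conditions: Dess–Martin periodinane (1.2 equiv), pyridine, CH2Cl2, 0 °C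
Reagents that add atoms: none
Why: Buffered Dess–Martin oxidation takes the primary alcohol to the aldehyde under near-neutral conditions that spare the acid-labile vinyl oxirane (the descriptor at C2 changes only because the CIP priorities change).

Step 4
Reactants: 4 (2S,3S)-3-ethenyl-3-methyloxirane-2-carbaldehyde; 5 isobutylmagnesium bromide
Product: 6 1-[(2R,3S)-3-ethenyl-3-methyloxiran-2-yl]-3-methylbutan-1-ol (both carbinol epimers)
Conditions: THF, −78 °C; then H2O
Reagents that add atoms: none
Why: Grignard 1,2-addition to the aldehyde at −78 °C is far faster than oxirane opening, and the stereorandom carbinol centre is removed in the next step.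

Step 5
Reactants: 6 1-[(2R,3S)-3-ethenyl-3-methyloxiran-2-yl]-3-methylbutan-1-ol
Product: 7 1-[(2S,3S)-3-ethenyl-3-methyloxiran-2-yl]-3-methylbutan-1-one
Conditions: Dess–Martin periodinane (1.3 equiv), pyridine, CH2Cl2, 0 °C to rt
Reagents that add atoms: none
Why: Dess–Martin oxidation converges both carbinol epimers on one ketone, and the oxirane C–H next to the carbonyl is not enolisable under these conditions, so C10 is not scrambled.

## Fragment B (dienal)

Step 6
Reactants: 8 but-3-yn-1-ol
Product: 9 (but-3-yn-1-yloxy)(tert-butyl)dimethylsilane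
Conditions: TBSCl, imidazole, CH2Cl2, 0 °C to rt
Reagents that add atoms: tert-butyldimethylsilyl chloride CC(C)(C)[Si](C)(C)Cl
Why: Imidazole-promoted silylation masks the hydroxyl so that no aluminium alkoxide forms in the carbometalation and the following intermediates are non-volatile and easy to purify.

Step 7
Reactants: 9 (but-3-yn-1-yloxy)(tert-butyl)dimethylsilane
Product: 11 tert-butyl{[(3E)-4-iodo-3-methylbut-3-en-1-yl]oxy}dimethylsilane, via alkenyldimethylalane 10 (not isolated)
Conditions: Me3Al (2 equiv), Cp2ZrCl2 (20 mol%), CH2Cl2, 0 °C to rt; then I2, THF, −30 to 0 °C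
Reagents that add atoms: trimethylaluminium C[Al](C)C; iodine II
Why: Negishi zirconium-catalysed carboalumination adds Me–Al syn across the terminal alkyne with methyl on the internal carbon, and iodinolysis of the C–Al bond with retention gives the E vinyl iodide that becomes the 4E olefin.

Step 8
Reactants: 11 tert-butyl{[(3E)-4-iodo-3-methylbut-3-en-1-yl]oxy}dimethylsilane; 12 tributyl(ethenyl)stannane
Product: 13 tert-butyl(dimethyl){[(3E)-3-methylhexa-3,5-dien-1-yl]oxy}silane
Conditions: Pd(MeCN)2Cl2 (5 mol%), DMF, rt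
Reagents that add atoms: none
Why: Stille coupling proceeds with retention of the alkenyl iodide geometry, so the 3E diene is obtained.

Step 9
Reactants: 13 tert-butyl(dimethyl){[(3E)-3-methylhexa-3,5-dien-1-yl]oxy}silane
Product: 14 (3E)-3-methylhexa-3,5-dien-1-ol
Conditions: HF·pyridine, pyridine, THF, 0 °C to rt
Reagents that add atoms: none
Why: Fluoride-driven desilylation (strong Si–F bond) frees the primary alcohol, and the buffered reagent does not touch the diene.

Step 10
Reactants: 14 (3E)-3-methylhexa-3,5-dien-1-ol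
Product: 15 (3E)-3-methylhexa-3,5-dienal
Conditions: Dess–Martin periodinane (1.2 equiv), pyridine, CH2Cl2, 0 °C; used at once as a cold solution
Reagents that add atoms: none
Why: Dess–Martin oxidation is mild enough to give the β,γ-unsaturated aldehyde without moving the olefin into conjugation, provided the aldehyde is used immediately.

## Union and endgame

Step 11
Reactants: 7 1-[(2S,3S)-3-ethenyl-3-methyloxiran-2-yl]-3-methylbutan-1-one; 15 (3E)-3-methylhexa-3,5-dienal
Product: 17 (2R,3S,5E)-1-[(2S,3S)-3-ethenyl-3-methyloxiran-2-yl]-3-hydroxy-5-methyl-2-(propan-2-yl)octa-5,7-dien-1-one, via (Z)-enol dibutylborinate 16 (not isolated)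
Conditions: n-Bu2BOTf (1.2 equiv), i-Pr2NEt (1.5 equiv), CH2Cl2, −78 °C, 1 h; then 15 (1.5 equiv), −78 to −30 °C; pH 7 buffer, MeOH, 30% H2O2, 0 °C
Reagents that add atoms: none
Why: In this boron-mediated syn aldol the (Z)-enol borinate reacts through a closed Zimmerman–Traxler transition state to give the C7/C8 syn pair, and the facial sense is expected (not proven) to come from the oxirane C–O lying anti to the enolate C–O so that the aldehyde adds anti to the fully substituted C1.

Step 12
Reactants: 17 (2R,3S,5E)-1-[(2S,3S)-3-ethenyl-3-methyloxiran-2-yl]-3-hydroxy-5-methyl-2-(propan-2-yl)octa-5,7-dien-1-one; 18 3,4,5-trimethoxybenzaldehyde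
Product: 19 (1R,2S,3S,5E)-1-[(2R,3S)-3-ethenyl-3-methyloxiran-2-yl]-1-hydroxy-5-methyl-2-(propan-2-yl)octa-5,7-dien-3-yl 3,4,5-trimethoxybenzoate
Conditions: SmI2 (0.3 equiv) stirred first with 18 (5 equiv) in THF at rt until colourless (trivalent samarium pinacolate catalyst); then 17, −10 °C
Reagents that add atoms: none
Why: In the Evans–Tishchenko reaction the samarium-bound hemiacetal formed on O7 delivers hydride intramolecularly to the ketone through a chair-like bicyclic transition state, which gives the 7,9-anti diol monoester with the aroyl group on O7 and the free hydroxyl at C9 (9R).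

Step 13
Reactants: 19 (1R,2S,3S,5E)-1-[(2R,3S)-3-ethenyl-3-methyloxiran-2-yl]-1-hydroxy-5-methyl-2-(propan-2-yl)octa-5,7-dien-3-yl 3,4,5-trimethoxybenzoate
Product: 20 (1S,2Z,4E,7S,8S,9R,10R)-9-hydroxy-1,5-dimethyl-8-(propan-2-yl)-11-oxabicyclo[8.1.0]undeca-2,4-dien-7-yl 3,4,5-trimethoxybenzoate
Conditions: second-generation Hoveyda–Grubbs catalyst (10 mol%), 1,4-benzoquinone (20 mol%), toluene, 0.5 mM, 80 °C, slow addition of 19, argon sparge
Reagents that add atoms: none
Why: Ring-closing metathesis joins the two monosubstituted termini (diene end and vinyl oxirane) with loss of ethene while the trisubstituted 4E olefin stays inert, the cis-oxirane and E-olefin pre-fold the chain, and the geometry of the new C2=C3 bond is irrelevant because it is reduced next.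

Step 14
Reactants: 20 (1S,2Z,4E,7S,8S,9R,10R)-9-hydroxy-1,5-dimethyl-8-(propan-2-yl)-11-oxabicyclo[8.1.0]undeca-2,4-dien-7-yl 3,4,5-trimethoxybenzoate
Product: 21 (1S,4E,7S,8S,9R,10R)-9-hydroxy-1,5-dimethyl-8-(propan-2-yl)-11-oxabicyclo[8.1.0]undec-4-en-7-yl 3,4,5-trimethoxybenzoate
Conditions: 2-nitrobenzenesulfonylhydrazide (4 equiv, in portions), Et3N, CH2Cl2, rt; stopped when 20 is consumed
Reagents that add atoms: none
Why: Diimide reduction transfers H2 in a concerted syn fashion to the cis-disubstituted C2=C3 bond much faster than to the trisubstituted C4=C5 bond and, unlike metal-catalysed hydrogenation, does not hydrogenolyse the allylic oxirane or touch the ester.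

## Compound list

1 | (2Z)-3-methylpent-2-en-4-yn-1-ol | C#C/C(C)=C\CO | starting material
2 | (2Z)-3-methylpenta-2,4-dien-1-ol | C=C/C(C)=C\CO | intermediate
3 | [(2R,3S)-3-ethenyl-3-methyloxiran-2-yl]methanol | C=C[C@]1(C)O[C@@H]1CO | intermediate
4 | (2S,3S)-3-ethenyl-3-methyloxirane-2-carbaldehyde | C=C[C@]1(C)O[C@@H]1C=O | intermediate
5 | isobutylmagnesium bromide | CC(C)C[Mg]Br | starting material
6 | 1-[(2R,3S)-3-ethenyl-3-methyloxiran-2-yl]-3-methylbutan-1-ol (both carbinol epimers) | C=C[C@]1(C)O[C@@H]1C(O)CC(C)C | intermediate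
7 | 1-[(2S,3S)-3-ethenyl-3-methyloxiran-2-yl]-3-methylbutan-1-one | C=C[C@]1(C)O[C@@H]1C(=O)CC(C)C | intermediate
8 | but-3-yn-1-ol | C#CCCO | starting material
9 | (but-3-yn-1-yloxy)(tert-butyl)dimethylsilane | C#CCCO[Si](C)(C)C(C)(C)C | intermediate
10 | [(1E)-4-{[tert-butyl(dimethyl)silyl]oxy}-2-methylbut-1-en-1-yl](dimethyl)alumane | C[Al](C)/C=C(\C)CCO[Si](C)(C)C(C)(C)C | intermediate (not isolated)
11 | tert-butyl{[(3E)-4-iodo-3-methylbut-3-en-1-yl]oxy}dimethylsilane | I/C=C(\C)CCO[Si](C)(C)C(C)(C)C | intermediate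
12 | tributyl(ethenyl)stannane | C=C[Sn](CCCC)(CCCC)CCCC | starting material
13 | tert-butyl(dimethyl){[(3E)-3-methylhexa-3,5-dien-1-yl]oxy}silane | C=C/C=C(\C)CCO[Si](C)(C)C(C)(C)C | intermediate
14 | (3E)-3-methylhexa-3,5-dien-1-ol | C=C/C=C(\C)CCO | intermediate
15 | (3E)-3-methylhexa-3,5-dienal | C=C/C=C(\C)CC=O | intermediate
16 | (1Z)-1-[(2R,3S)-3-ethenyl-3-methyloxiran-2-yl]-3-methylbut-1-en-1-yl dibutylborinate | CCCCB(CCCC)O/C(=C\C(C)C)[C@H]1O[C@@]1(C)C=C | intermediate (not isolated)
17 | (2R,3S,5E)-1-[(2S,3S)-3-ethenyl-3-methyloxiran-2-yl]-3-hydroxy-5-methyl-2-(propan-2-yl)octa-5,7-dien-1-one | C=C/C=C(\C)C[C@H](O)[C@@H](C(C)C)C(=O)[C@H]1O[C@@]1(C)C=C | intermediate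
18 | 3,4,5-trimethoxybenzaldehyde | COc1cc(C=O)cc(OC)c1OC | starting material
19 | (1R,2S,3S,5E)-1-[(2R,3S)-3-ethenyl-3-methyloxiran-2-yl]-1-hydroxy-5-methyl-2-(propan-2-yl)octa-5,7-dien-3-yl 3,4,5-trimethoxybenzoate | C=C/C=C(\C)C[C@H](OC(=O)c1cc(OC)c(OC)c(OC)c1)[C@@H](C(C)C)[C@@H](O)[C@H]2O[C@@]2(C)C=C | intermediate
20 | (1S,2Z,4E,7S,8S,9R,10R)-9-hydroxy-1,5-dimethyl-8-(propan-2-yl)-11-oxabicyclo[8.1.0]undeca-2,4-dien-7-yl 3,4,5-trimethoxybenzoate | COc1cc(C(=O)O[C@H]2C/C(C)=C/C=C\[C@]3(C)O[C@@H]3[C@H](O)[C@@H]2C(C)C)cc(OC)c1OC | intermediate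
21 | (1S,4E,7S,8S,9R,10R)-9-hydroxy-1,5-dimethyl-8-(propan-2-yl)-11-oxabicyclo[8.1.0]undec-4-en-7-yl 3,4,5-trimethoxybenzoate | COc1cc(C(=O)O[C@H]2C/C(C)=C/CC[C@]3(C)O[C@@H]3[C@H](O)[C@@H]2C(C)C)cc(OC)c1OC | target

## Step count and risks

Total step count: 14.
Longest linear sequence: 9 steps (steps 1–5 then 11–14; the branch through steps 6–10 then 11–14 is equally long).

**Step 13 (ring-closing metathesis).** A ten-membered ring holding an E olefin, a new Z olefin and a cis-oxirane is strained, so dimerisation or a stalled conjugated ruthenium carbene may win. The fallback sets out from 17 and closes the ring one step earlier, where C9 is still sp2 and the hydrogen-bonded hydroxy ketone folds the chain. The same ruthenium catalyst under the same dilution turns 17 into the macrocyclic hydroxy ketone (1S,2Z,4E,7S,8R,10S)-7-hydroxy-1,5-dimethyl-8-(propan-2-yl)-11-oxabicyclo[8.1.0]undeca-2,4-dien-9-one F1. An Evans–Tishchenko reaction of F1 with 18 (SmI2 pre-stirred with the aldehyde, THF, −10 °C) then sets C9 and the ester inside the ring and comes back to the route at 20.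

**Step 11 (boron aldol).** The sense of facial control by the oxirane is a model-based prediction, and the boron triflate may also ionise the tertiary allylic oxirane.

**Step 12 (Evans–Tishchenko).** Residual divalent samarium could open the α,β-epoxy ketone, and the Lewis-acidic trivalent samarium could attack the vinyl oxirane. The fallback sets out from 17 and separates acylation from reduction. 3,4,5-Trimethoxybenzoyl chloride with pyridine and DMAP in CH2Cl2 at 0 °C gives the keto ester (2R,3S,5E)-1-[(2S,3S)-3-ethenyl-3-methyloxiran-2-yl]-5-methyl-1-oxo-2-(propan-2-yl)octa-5,7-dien-3-yl 3,4,5-trimethoxybenzoate F2. Zn(BH4)2 in Et2O at −20 °C then reduces the ketone under chelation between the oxirane and carbonyl oxygens to the erythro epoxy alcohol, which is 19, where the route is rejoined.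

## Further compounds

F1 | step 13 | (1S,2Z,4E,7S,8R,10S)-7-hydroxy-1,5-dimethyl-8-(propan-2-yl)-11-oxabicyclo[8.1.0]undeca-2,4-dien-9-one | O[C@H]1C/C(C)=C/C=C\[C@]2(C)O[C@@H]2C(=O)[C@@H]1C(C)C
F2 | step 12 | (2R,3S,5E)-1-[(2S,3S)-3-ethenyl-3-methyloxiran-2-yl]-5-methyl-1-oxo-2-(propan-2-yl)octa-5,7-dien-3-yl 3,4,5-trimethoxybenzoate | C=C/C=C(\C)C[C@H](OC(=O)c1cc(OC)c(OC)c(OC)c1)[C@@H](C(C)C)C(=O)[C@H]2O[C@@]2(C)C=C
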